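**Strategy.** Everything rests on the biosynthetic logic of isoflavonoids: ring B is not coupled to C3 but migrates there from C2. A 2'-hydroxychalcone, assembled by aldol condensation, undergoes a thallium(III)-triggered oxidative 1,2-aryl shift, and the rearranged acetal closes the pyranone ring in the same flask; the C3–C1' bond and the O1–C2 bond are thus formed in one operation. The step exploits the methoxy group at C2', ortho to the migrating carbon C1', which stabilises the bridged phenonium ion, and the fully substituted ring A (C5 to C8), which offers no aryl C–H to the oxidant. The precursor is an open-chain 1,3-diarylpropenone that carries both rings complete.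

Key step: step 5

Remark: the target has no stereocentre and the C3–C1' axis (one ortho substituent on ring B) rotates freely, so the compound is achiral and "single enantiomer" requires no stereocontrol.

**Step 1**
Reactants: 1 1,2,3,4-tetramethoxybenzene
Product: 4 2,3,4,5-tetramethoxyphenol, via tetramethoxyphenyllithium 2 (not isolated), via lithium aryltrimethoxyborate 3 (not isolated)
Conditions: n-BuLi, TMEDA, THF, 0 °C → rt; B(OMe)3, −78 °C → rt; AcOH, 30% H2O2, 0 °C → rt
Reagents that add atoms: hydrogen peroxide, OO
Why: Methoxy-directed ortho-lithiation can only occur at the two equivalent C–H positions of the symmetric arene, and borylation followed by peroxide oxidation of the aryl borate (aryl shift from boron to oxygen) should deliver the phenol.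

**Step 2**
Reactants: 4 2,3,4,5-tetramethoxyphenol
Product: 6 1-(2-hydroxy-3,4,5,6-tetramethoxyphenyl)ethan-1-one, via 2,3,4,5-tetramethoxyphenyl acetate 5 (not isolated)
Conditions: Ac2O, BF3·OEt2, 80 °C; aq. work-up
Reagents that add atoms: acetic anhydride, CC(=O)OC(C)=O
Why: O-acetylation followed by Lewis-acid Fries rearrangement must place the acetyl group on the only free ring carbon, which is ortho to the phenol and activated by ortho and para methoxy groups, and the product is stabilised by the OH···O=C hydrogen bond.

**Step 3**
Reactants: 7 3-hydroxy-2-methoxybenzaldehyde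
Product: 8 3-(benzyloxy)-2-methoxybenzaldehyde
Conditions: BnBr, K2CO3, DMF, 50 °C
Reagents that add atoms: benzyl bromide, BrCc1ccccc1
Why: Williamson ether synthesis on the only phenol masks the ring-B hydroxyl, which would otherwise be oxidised in step 5, as an ether that step 6 removes.

**Step 4**
Reactants: 6 1-(2-hydroxy-3,4,5,6-tetramethoxyphenyl)ethan-1-one; 8 3-(benzyloxy)-2-methoxybenzaldehyde
Product: 10 (2E)-3-[3-(benzyloxy)-2-methoxyphenyl]-1-(2-hydroxy-3,4,5,6-tetramethoxyphenyl)prop-2-en-1-one, via racemic aldol adduct 9 (not isolated)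
Conditions: 50% aq. KOH, EtOH, rt; then dil. HCl, 0 °C
Reagents that add atoms: none
Why: Claisen–Schmidt condensation of the methyl ketone enolate with a non-enolisable aldehyde, with E1cB dehydration of the aldol giving the conjugated E-alkene under thermodynamic control.

**Step 5**
Reactants: 10 (2E)-3-[3-(benzyloxy)-2-methoxyphenyl]-1-(2-hydroxy-3,4,5,6-tetramethoxyphenyl)prop-2-en-1-one
Product: 12 3-[3-(benzyloxy)-2-methoxyphenyl]-5,6,7,8-tetramethoxy-4H-chromen-4-one, via rearranged dimethyl acetal 11 (not isolated)
Conditions: Tl(NO3)3·3H2O (1.1 equiv), MeOH, rt; then 10% aq. HCl, 60 °C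
Reagents that add atoms: none
Why: Tl(III) adds across the enone C=C (oxythallation, methanol at the benzylic Cβ and thallium at Cα), and reductive loss of Tl(I) from Cα is accompanied by an anti 1,2-shift of ring B from Cβ to Cα through a phenonium ion, the resulting methoxycarbenium ion at Cβ being trapped by methanol as acetal 11. On acidification the acetal ionises and the ring-A hydroxyl attacks the oxocarbenium carbon in a 6-exo-trig closure, after which loss of methanol gives the C2=C3 bond of the 4-pyranone. The closest known reaction type is the thallium(III) nitrate oxidative rearrangement of 2'-hydroxychalcones to isoflavones, the chemical counterpart of the aryl migration of isoflavone synthase. No stereocentre has to be controlled, since the racemic centre of 11 becomes the sp2 carbon C3. The step needs aryl migration to win over hydride shift, aurone formation and ring oxidation; this is secured by the ortho-methoxy donor at C2' on the migrating ring, by the hydrogen bond that ties the ring-A phenol to the carbonyl, and by the absence of any C–H on ring A. Only the free hydroxyl, not the flanking methoxy group, can cyclise, so the 5-OMe/O1 regiochemistry is unambiguous.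

**Step 6**
Reactants: 12 3-[3-(benzyloxy)-2-methoxyphenyl]-5,6,7,8-tetramethoxy-4H-chromen-4-one
Product: 15 5-hydroxy-3-(3-hydroxy-2-methoxyphenyl)-6,7,8-trimethoxy-4H-chromen-4-one (5,3'-dihydroxy-6,7,8,2'-tetramethoxyisoflavone), via 3'-O-dichloroboryl ether 13 (not isolated), via 5,3'-bis(O-dichloroboryl) isoflavone 14 (not isolated)
Conditions: BCl3 (1 M in CH2Cl2, 4 equiv), C6HMe5 (3 equiv), CH2Cl2, −78 °C → 0 °C; then MeOH, aq. NaHCO3
Reagents that add atoms: none
Why: BCl3 should cleave the benzyl ether at low temperature (benzyl cation intercepted by pentamethylbenzene in a Friedel–Crafts alkylation) and, on warming, only the 5-methoxy group through the six-membered boron chelate with the C4 carbonyl (chelation-controlled Lewis-acid ether cleavage), the non-chelated methyl ethers at C6, C7, C8 and C2' remaining, and aqueous work-up hydrolyses the B–O bonds.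

**Compound list**

1 | 1,2,3,4-tetramethoxybenzene | COc1ccc(OC)c(OC)c1OC | starting material
2 | (2,3,4,5-tetramethoxyphenyl)lithium | [Li]c1cc(OC)c(OC)c(OC)c1OC | intermediate
3 | lithium trimethoxy(2,3,4,5-tetramethoxyphenyl)borate | [Li+].CO[B-](OC)(OC)c1cc(OC)c(OC)c(OC)c1OC | intermediate
4 | 2,3,4,5-tetramethoxyphenol | COc1cc(O)c(OC)c(OC)c1OC | intermediate
5 | 2,3,4,5-tetramethoxyphenyl acetate | CC(=O)Oc1cc(OC)c(OC)c(OC)c1OC | intermediate
6 | 1-(2-hydroxy-3,4,5,6-tetramethoxyphenyl)ethan-1-one | CC(=O)c1c(O)c(OC)c(OC)c(OC)c1OC | intermediate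
7 | 3-hydroxy-2-methoxybenzaldehyde | COc1c(O)cccc1C=O | starting material
8 | 3-(benzyloxy)-2-methoxybenzaldehyde | COc1c(OCc2ccccc2)cccc1C=O | intermediate
9 | 3-[3-(benzyloxy)-2-methoxyphenyl]-3-hydroxy-1-(2-hydroxy-3,4,5,6-tetramethoxyphenyl)propan-1-one (racemic) | COc1c(OCc2ccccc2)cccc1C(O)CC(=O)c1c(O)c(OC)c(OC)c(OC)c1OC | intermediate
10 | (2E)-3-[3-(benzyloxy)-2-methoxyphenyl]-1-(2-hydroxy-3,4,5,6-tetramethoxyphenyl)prop-2-en-1-one | COc1c(OCc2ccccc2)cccc1/C=C/C(=O)c1c(O)c(OC)c(OC)c(OC)c1OC | intermediate
11 | 2-[3-(benzyloxy)-2-methoxyphenyl]-1-(2-hydroxy-3,4,5,6-tetramethoxyphenyl)-3,3-dimethoxypropan-1-one (racemic) | COC(OC)C(c1cccc(OCc2ccccc2)c1OC)C(=O)c1c(O)c(OC)c(OC)c(OC)c1OC | intermediate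
12 | 3-[3-(benzyloxy)-2-methoxyphenyl]-5,6,7,8-tetramethoxy-4H-chromen-4-one | COc1c(OCc2ccccc2)cccc1-c1coc2c(OC)c(OC)c(OC)c(OC)c2c1=O | intermediate
13 | 3-[3-(dichloroboryloxy)-2-methoxyphenyl]-5,6,7,8-tetramethoxy-4H-chromen-4-one | COc1c(OB(Cl)Cl)cccc1-c1coc2c(OC)c(OC)c(OC)c(OC)c2c1=O | intermediate
14 | 5-(dichloroboryloxy)-3-[3-(dichloroboryloxy)-2-methoxyphenyl]-6,7,8-trimethoxy-4H-chromen-4-one | COc1c(OB(Cl)Cl)cccc1-c1coc2c(OC)c(OC)c(OC)c(OB(Cl)Cl)c2c1=O | intermediate
15 | 5-hydroxy-3-(3-hydroxy-2-methoxyphenyl)-6,7,8-trimethoxy-4H-chromen-4-one (5,3'-dihydroxy-6,7,8,2'-tetramethoxyisoflavone) | COc1c(O)cccc1-c1coc2c(OC)c(OC)c(OC)c(O)c2c1=O | target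

**Route statistics**

Total step count: 6.
Longest linear sequence: 5 steps (1 → 4 → 6 → 10 → 12 → 15; steps 1, 2, 4, 5, 6).

**Steps most likely to fail**

Step 5. Thallium(III) may oxidise the electron-rich free phenol of ring A (oxidative demethylation towards a quinone), or the phenol oxygen may capture the oxythallation adduct before the aryl group migrates. The fallback removes the free phenol before the oxidation and uses iodine(III) on the cyclic ketone. It sets out from chalcone 10, which should close by oxa-Michael addition (NaOAc, EtOH, reflux) to the flavanone 2-[3-(benzyloxy)-2-methoxyphenyl]-5,6,7,8-tetramethoxychroman-4-one F1. Treatment with PhI(OH)OTs in MeCN at reflux should then iodanate the enol at C3 and drive the 2,3-shift of ring B with assistance from the O1 lone pair, and loss of a proton should return the route at isoflavone 12.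

Step 6. Prolonged contact with BCl3 may remove further methyl groups through neighbouring boron–oxygen chelation (at C6 from the 5-O–B group, at C2' from the 3'-O–B group), or the 5-O-demethylation may stall. The fallback separates the two deprotections and uses no Lewis acid. It sets out from 12, where hydrogenolysis (H2, Pd/C, EtOAc–MeOH, rt) should give 3-(3-hydroxy-2-methoxyphenyl)-5,6,7,8-tetramethoxy-4H-chromen-4-one F2. Protic, carbonyl-assisted cleavage of the peri 5-methoxy group (conc. HCl, EtOH, reflux), which does not engage the ring-B oxygens, should then return the route at target 15.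

Step 1. Lithiation of the weakly activated arene may be incomplete, or the very electron-rich phenol may be over-oxidised towards a quinone during the peroxide stage. The fallback introduces the oxygen through a carbonyl group. It sets out from 1, where Rieche formylation (Cl2CHOMe, TiCl4, CH2Cl2, 0 °C) should give 2,3,4,5-tetramethoxybenzaldehyde F3. Baeyer–Villiger oxidation (mCPBA, CH2Cl2, rt) should give 2,3,4,5-tetramethoxyphenyl formate F4, and hydrolysis (aq. KOH, MeOH, then acidification) should return the route at phenol 4.

**Further compounds**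

F1 | step 5 | 2-[3-(benzyloxy)-2-methoxyphenyl]-5,6,7,8-tetramethoxychroman-4-one (racemic) | COc1c(OCc2ccccc2)cccc1C1CC(=O)c2c(OC)c(OC)c(OC)c(OC)c2O1
F2 | step 6 | 3-(3-hydroxy-2-methoxyphenyl)-5,6,7,8-tetramethoxy-4H-chromen-4-one | COc1c(O)cccc1-c1coc2c(OC)c(OC)c(OC)c(OC)c2c1=O
F3 | step 1 | 2,3,4,5-tetramethoxybenzaldehyde | COc1cc(C=O)c(OC)c(OC)c1OC
F4 | step 1 | 2,3,4,5-tetramethoxyphenyl formate | COc1cc(OC=O)c(OC)c(OC)c1OC
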